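## Retrosynthetic overview

1. Feature: in ring A (C1 ketone, C2=C3–OMe, C4 mixed ketal, C5H2, C6–allyl) the ketal carbon C4 and the ketone α-carbon C6 are 1,3-related across C5H2. A C4–C6 bond therefore makes a donor–acceptor cyclopropane (aryloxy donor on C4, C1 carbonyl acceptor on C6), and its invertive methanolysis gives the ketal.
2. Target 21 ⇐ C6 allylation and C6 proton adjustment of enone 17 ⇐ ring-expanding methanolysis of bicyclo[3.1.0]hexenone 15.
3. 15 ⇐ intramolecular carbene cyclopropanation of dienyl diazoketone 14 (bonds C5–C6 and C4–C6, five- and three-membered rings, both stereocentres).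
4. 14 ⇐ (2E)-dienoic acid 12 ⇐ eliminative opening of dihydropyranone 10 ⇐ vinylogous aldol of aryl ether 7 with formaldehyde; 7 ⇐ phenol 5 (allylation/Claisen of 1) + bromo ester 6.
5. Ring order: arene (bought) → five- and three-membered rings together (step 7) → ring A by expansion (step 8).

Key step: step 7

Assumption: ring A carries the target numbering throughout, bromo ester 6 is bought as the (E) isomer, and Rh2(PTTL)4 is taken as the enantiomer that gives the (1R,5R) bicycle.

## Route

Step 1
Reactants: 1 3,4-dimethoxyphenol; 2 allyl bromide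
Product: 3 4-(allyloxy)-1,2-dimethoxybenzene
Conditions: K2CO3, acetone, reflux
Reagents that add atoms: none
Why: Williamson ether synthesis, the phenoxide displacing bromide from the allylic halide by SN2.

Step 2
Reactants: 3 4-(allyloxy)-1,2-dimethoxybenzene
Product: 5 2-allyl-4,5-dimethoxyphenol, via dienone tautomer 4 (not isolated)
Conditions: N,N-diethylaniline, 200 °C
Reagents that add atoms: none
Why: Aromatic Claisen rearrangement, which should favour the unhindered ortho carbon (the other ortho position is flanked by a methoxy group), followed by tautomerisation of dienone 4 to the phenol.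

Step 3
Reactants: 5 2-allyl-4,5-dimethoxyphenol; 6 methyl (E)-4-bromo-3-methoxybut-2-enoate
Product: 7 methyl (E)-4-(2-allyl-4,5-dimethoxyphenoxy)-3-methoxybut-2-enoate
Conditions: K2CO3, acetone, reflux
Reagents that add atoms: none
Why: Williamson ether synthesis at the activated primary bromide; the (E) enol ether geometry is untouched.

Step 4
Reactants: 7 methyl (E)-4-(2-allyl-4,5-dimethoxyphenoxy)-3-methoxybut-2-enoate
Product: 10 rac-5-(2-allyl-4,5-dimethoxyphenoxy)-4-methoxy-5,6-dihydro-2H-pyran-2-one, via lithium dienolate 8 (not isolated), via lithium aldolate 9 (not isolated)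
Conditions: LiN(iPr)2, THF, −78 °C; HCHO gas (cracked paraformaldehyde), −78 to 0 °C; AcOH
Reagents that add atoms: formaldehyde, C=O
Why: Vinylogous aldol of a 3-methoxy-2-enoate dienolate, which reacts at the γ-carbon as in the standard construction of 4-methoxy-5,6-dihydropyran-2-ones; the (E) geometry holds the new alkoxide cis to the ester, so it lactonises with loss of methoxide.

Step 5
Reactants: 10 rac-5-(2-allyl-4,5-dimethoxyphenoxy)-4-methoxy-5,6-dihydro-2H-pyran-2-one
Product: 12 (2E)-4-(2-allyl-4,5-dimethoxyphenoxy)-3-methoxypenta-2,4-dienoic acid, via potassium dienoate 11 (not isolated)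
Conditions: KOtBu, THF, 0 °C; then cold 1 M HCl to pH 4
Reagents that add atoms: none
Why: Vinylogous E1cB opening of a 4-methoxy-5,6-dihydropyran-2-one (deprotonation at C5, expulsion of the lactone carboxylate from C6) creates the terminal aryl enol ether; the ring fixes the carboxyl group cis to it, which is the (2E) geometry the cyclisation needs.

Step 6
Reactants: 12 (2E)-4-(2-allyl-4,5-dimethoxyphenoxy)-3-methoxypenta-2,4-dienoic acid
Product: 14 (3E)-5-(2-allyl-4,5-dimethoxyphenoxy)-1-diazo-4-methoxyhexa-3,5-dien-2-one, via acid chloride 13 (not isolated)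
Conditions: 1-chloro-N,N,2-trimethylprop-1-en-1-amine, CH2Cl2, 0 °C; then CH2N2 (3 equiv), Et2O, 0 °C, dark
Reagents that add atoms: diazomethane, C=[N+]=[N-]
Why: The α-chloroenamine makes the acid chloride under neutral conditions that spare both enol ethers, and acylation of diazomethane (first stage of the Arndt–Eistert sequence) gives the diazoketone; the push–pull methoxy enone is a poor dipolarophile.

Step 7
Reactants: 14 (3E)-5-(2-allyl-4,5-dimethoxyphenoxy)-1-diazo-4-methoxyhexa-3,5-dien-2-one
Product: 15 (1R,5R)-5-(2-allyl-4,5-dimethoxyphenoxy)-4-methoxybicyclo[3.1.0]hex-3-en-2-one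
Conditions: Rh2(PTTL)4 (dirhodium tetrakis[N-phthaloyl-tert-leucinate], 1 mol %) of the handedness that delivers (1R,5R)-15, CH2Cl2, 0 °C, slow addition of 14, dark
Reagents that add atoms: none
Why: Loss of N2 at the dirhodium centre gives an electrophilic acyl carbene at C6, which attacks the terminal carbon C5 of the aryl enol ether while positive charge builds at C4 (stabilised by the aryloxy oxygen) and then closes the C4–C6 bond, an asynchronous [2+1] addition. The closest known reaction type is the enantioselective intramolecular cyclopropanation of α-diazoketones bearing a γ,δ-alkene by chiral dirhodium carboxylates or copper bis(oxazoline) complexes, which gives bicyclo[3.1.0]hexan-2-ones. The five-membered ring (C6–C1–C2–C3–C4) closes in the exo mode, C5 staying outside it, and the three-membered ring (C4–C5–C6) closes by cheletropic carbene addition. The new stereocentres C4 and C6 are the bridgeheads: their relative configuration is fixed because only the cis-fused bicycle can form, and their absolute configuration is set by the N-phthaloyl-tert-leucinate ligands, which should let only one enantioface of the twisted C4=C5 bond reach the carbene. The step needs chemoselectivity for the enol ether over Büchner addition to the electron-rich arene, over the remote allyl alkene and over C–H insertion into the C3 methoxy group; the (E) geometry of C2=C3 holds the enol ether cis to the acyl carbene and the methoxy group trans and out of reach, and the arene and allyl group could only be reached through rings of seven or more atoms.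

Step 8
Reactants: 15 (1R,5R)-5-(2-allyl-4,5-dimethoxyphenoxy)-4-methoxybicyclo[3.1.0]hex-3-en-2-one
Product: 17 (R)-4-(2-allyl-4,5-dimethoxyphenoxy)-3,4-dimethoxycyclohex-2-en-1-one, via dienol 16 (not isolated)
Conditions: pyridinium p-toluenesulfonate (10 mol %), MeOH/CH2Cl2 1:1, −20 to 0 °C; Et3N quench
Reagents that add atoms: methanol, CO
Why: Proposed new method: protonation of the vinylogous ester carbonyl polarises the C4–C6 bond of the donor–acceptor cyclopropane, and methanol should attack C4 from the side opposite C6 in a solvent-assisted SN2-like opening, which releases the ring strain, expands the five-membered ring to ring A and turns the bridgehead configuration, with inversion, into the (R) ketal; a free cation is disfavoured because C4 adjoins the electron-poor β-carbon of the enone, and the mild buffer should leave the product ketal un-ionised; the closest known reaction types are the Lewis-acid-catalysed invertive alcoholysis of aryl-donor cyclopropane diesters and the acid methanolysis of 2-alkoxycyclopropyl ketones to γ-keto acetals; dienol 16 then tautomerises to enone 17.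

Step 9
Reactants: 17 (R)-4-(2-allyl-4,5-dimethoxyphenoxy)-3,4-dimethoxycyclohex-2-en-1-one; 2 allyl bromide
Product: 19 (4R)-6-allyl-4-(2-allyl-4,5-dimethoxyphenoxy)-3,4-dimethoxycyclohex-2-en-1-one (C6 epimer mixture), via lithium dienolate 18 (not isolated)
Conditions: LiN(iPr)2, THF, −78 °C; allyl bromide, −78 to −30 °C
Reagents that add atoms: none
Why: Kinetic α'-deprotonation of the 3-alkoxy-enone at C6, its only enolisable position, gives the cross-conjugated dienolate, which is C-allylated by SN2; the electrophile should enter mainly anti to the bulky aryloxy group on C4 (6R), but either epimer is usable because C6 is reset in step 10.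

Step 10
Reactants: 19 (4R)-6-allyl-4-(2-allyl-4,5-dimethoxyphenoxy)-3,4-dimethoxycyclohex-2-en-1-one (C6 epimer mixture)
Product: 21 (4R,6S)-6-allyl-4-(2-allyl-4,5-dimethoxyphenoxy)-3,4-dimethoxycyclohex-2-en-1-one, via lithium dienolate 20 (not isolated)
Conditions: LiN(iPr)2, THF, −78 to −40 °C; inverse quench into AcOH/THF, −78 °C
Reagents that add atoms: none
Why: Deprotonation returns the planar dienolate, and kinetic diastereoselective protonation under 1,3-induction should deliver hydrogen to the C6 face opposite the 2-allyl-4,5-dimethoxyphenoxy group on C4, placing the allyl group cis to that aryloxy group (6S); the C4 ketal is base-stable and not enolisable, and any 6R epimer is separable and can be resubmitted.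

## Compound list

1 | 3,4-dimethoxyphenol | COc1ccc(O)cc1OC | starting material
2 | allyl bromide | C=CCBr | starting material
3 | 4-(allyloxy)-1,2-dimethoxybenzene | C=CCOc1ccc(OC)c(OC)c1 | intermediate
4 | 6-allyl-3,4-dimethoxycyclohexa-2,4-dien-1-one (not isolated) | O=C1C=C(OC)C(OC)=CC1CC=C | intermediate
5 | 2-allyl-4,5-dimethoxyphenol | C=CCc1cc(OC)c(OC)cc1O | intermediate
6 | methyl (E)-4-bromo-3-methoxybut-2-enoate | COC(=O)/C=C(/OC)CBr | starting material
7 | methyl (E)-4-(2-allyl-4,5-dimethoxyphenoxy)-3-methoxybut-2-enoate | COC(=O)/C=C(/OC)COc1cc(OC)c(OC)cc1CC=C | intermediate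
8 | lithium dienolate of 7, γ-deprotonated (not isolated) | COC([O-])=CC(OC)=COc1cc(OC)c(OC)cc1CC=C.[Li+] | intermediate
9 | lithium alkoxide of methyl (E)-4-(2-allyl-4,5-dimethoxyphenoxy)-5-hydroxy-3-methoxypent-2-enoate (not isolated) | [Li+].[O-]CC(Oc1cc(OC)c(OC)cc1CC=C)/C(OC)=C\C(=O)OC | intermediate
10 | rac-5-(2-allyl-4,5-dimethoxyphenoxy)-4-methoxy-5,6-dihydro-2H-pyran-2-one | COC1=CC(=O)OCC1Oc1cc(OC)c(OC)cc1CC=C | intermediate
11 | potassium (2E)-4-(2-allyl-4,5-dimethoxyphenoxy)-3-methoxypenta-2,4-dienoate (not isolated) | C=C(Oc1cc(OC)c(OC)cc1CC=C)/C(OC)=C\C(=O)[O-].[K+] | intermediate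
12 | (2E)-4-(2-allyl-4,5-dimethoxyphenoxy)-3-methoxypenta-2,4-dienoic acid | C=C(Oc1cc(OC)c(OC)cc1CC=C)/C(OC)=C\C(=O)O | intermediate
13 | (2E)-4-(2-allyl-4,5-dimethoxyphenoxy)-3-methoxypenta-2,4-dienoyl chloride (not isolated) | C=C(Oc1cc(OC)c(OC)cc1CC=C)/C(OC)=C\C(Cl)=O | intermediate
14 | (3E)-5-(2-allyl-4,5-dimethoxyphenoxy)-1-diazo-4-methoxyhexa-3,5-dien-2-one | C=C(Oc1cc(OC)c(OC)cc1CC=C)/C(OC)=C\C(=O)C=[N+]=[N-] | intermediate
15 | (1R,5R)-5-(2-allyl-4,5-dimethoxyphenoxy)-4-methoxybicyclo[3.1.0]hex-3-en-2-one | O=C1C=C(OC)[C@@]2(Oc3cc(OC)c(OC)cc3CC=C)C[C@@H]12 | intermediate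
16 | (R)-4-(2-allyl-4,5-dimethoxyphenoxy)-3,4-dimethoxycyclohexa-1,5-dien-1-ol (not isolated) | C=CCc1cc(OC)c(OC)cc1O[C@]1(OC)CC=C(O)C=C1OC | intermediate
17 | (R)-4-(2-allyl-4,5-dimethoxyphenoxy)-3,4-dimethoxycyclohex-2-en-1-one | C=CCc1cc(OC)c(OC)cc1O[C@]1(OC)CCC(=O)C=C1OC | intermediate
18 | lithium dienolate of 17 (not isolated) | C=CCc1cc(OC)c(OC)cc1O[C@]1(OC)CC=C([O-])C=C1OC.[Li+] | intermediate
19 | (4R)-6-allyl-4-(2-allyl-4,5-dimethoxyphenoxy)-3,4-dimethoxycyclohex-2-en-1-one, C6 epimer mixture | C=CCc1cc(OC)c(OC)cc1O[C@]1(OC)CC(CC=C)C(=O)C=C1OC | intermediate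
20 | lithium dienolate of 19 (not isolated) | C=CCc1cc(OC)c(OC)cc1O[C@]1(OC)CC(CC=C)=C([O-])C=C1OC.[Li+] | intermediate
21 | (4R,6S)-6-allyl-4-(2-allyl-4,5-dimethoxyphenoxy)-3,4-dimethoxycyclohex-2-en-1-one | C=CCc1cc(OC)c(OC)cc1O[C@]1(OC)C[C@H](CC=C)C(=O)C=C1OC | target

## Step count and risks

Total steps: 10. Longest linear sequence: 10 steps (1 to 21).

**Step 8 (proposed method).** The C4–C6 bond may ionise without nucleophilic assistance. The resulting planar, arenium-like cation would lose the C5 proton (aromatisation) or be captured on both faces (loss of the C4 configuration).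
Fallback, known chemistry, from 15 back to 17:
- The isomerisation is completed on purpose with catalytic CF3CO2H in CH2Cl2 (acid-catalysed bicyclohexenone-to-phenol rearrangement) to give 4-(2-allyl-4,5-dimethoxyphenoxy)-3-methoxyphenol F1.
- Oxidative dearomatisation of F1 with PhI(OAc)2 in MeOH at 0 °C adds methanol para to the phenol oxygen and gives racemic 4-(2-allyl-4,5-dimethoxyphenoxy)-3,4-dimethoxycyclohexa-2,5-dien-1-one F2.
- Conjugate reduction of the unsubstituted C5=C6 enone bond with [(Ph3P)CuH]6 in toluene gives racemic 4-(2-allyl-4,5-dimethoxyphenoxy)-3,4-dimethoxycyclohex-2-en-1-one F3; the vinylogous ester and the allyl groups should be left alone.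
- Preparative chromatography of F3 on a chiral stationary phase gives the (R) enantiomer, which is 17.

**Step 7 (key step).** An acceptor-only carbene may be poorly discriminated by the chiral carboxylate (low enantioface selection). The zwitterionic character of the addition may also divert material to aromatised or ylide-derived products.
Fallback, from 13 back to 17, adds a second acceptor so that a better-behaved acceptor/acceptor carbene is used:
- Acid chloride 13 is treated with PhSO2CH2Li (2 equiv, THF, −78 °C) to give (3E)-5-(2-allyl-4,5-dimethoxyphenoxy)-4-methoxy-1-(phenylsulfonyl)hexa-3,5-dien-2-one F4.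
- Diazo transfer with 4-acetamidobenzenesulfonyl azide and Et3N in MeCN gives (3E)-5-(2-allyl-4,5-dimethoxyphenoxy)-1-diazo-4-methoxy-1-(phenylsulfonyl)hexa-3,5-dien-2-one F5.
- Intramolecular cyclopropanation of this α-diazo-β-keto sulfone with CuOTf and the matching chiral bis(oxazoline) ligand gives (1S,5S)-5-(2-allyl-4,5-dimethoxyphenoxy)-4-methoxy-1-(phenylsulfonyl)bicyclo[3.1.0]hex-3-en-2-one F6.
- The doubly activated cyclopropane is opened with buffered methanol as in step 8 to give (4R)-4-(2-allyl-4,5-dimethoxyphenoxy)-3,4-dimethoxy-6-(phenylsulfonyl)cyclohex-2-en-1-one F7.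
- Reductive desulfonylation of F7 with Al/Hg in aqueous THF at 0 °C gives 17.

**Step 10.** The 1,3-induction from the C4 ketal may give too little facial bias in the protonation of dienolate 20, leaving a C6 epimer mixture.
Fallback, from 17 back to 21, replaces steps 9 and 10 by catalyst control:
- Enone 17 is deprotonated with LiN(SiMe3)2 (THF, −78 °C) and O-acylated with allyl chloroformate to give allyl [(4R)-4-(2-allyl-4,5-dimethoxyphenoxy)-4,5-dimethoxycyclohexa-1,5-dien-1-yl] carbonate F8.
- Decarboxylative allylic alkylation of F8 (Tsuji–Trost type) with Pd2(dba)3 and a chiral N,N'-(cyclohexane-1,2-diyl)bis[2-(diphenylphosphino)benzamide] ligand forms the C6–allyl bond under neutral conditions. Both ligand antipodes are run and the one matched to the 6S outcome is kept.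
- The tertiary centre cannot epimerise under these conditions, and the product is 21.

## Further compounds

F1 | step 8 | 4-(2-allyl-4,5-dimethoxyphenoxy)-3-methoxyphenol | C=CCc1cc(OC)c(OC)cc1Oc1ccc(O)cc1OC
F2 | step 8 | rac-4-(2-allyl-4,5-dimethoxyphenoxy)-3,4-dimethoxycyclohexa-2,5-dien-1-one | C=CCc1cc(OC)c(OC)cc1OC1(OC)C=CC(=O)C=C1OC
F3 | step 8 | rac-4-(2-allyl-4,5-dimethoxyphenoxy)-3,4-dimethoxycyclohex-2-en-1-one | C=CCc1cc(OC)c(OC)cc1OC1(OC)CCC(=O)C=C1OC
F4 | step 7 | (3E)-5-(2-allyl-4,5-dimethoxyphenoxy)-4-methoxy-1-(phenylsulfonyl)hexa-3,5-dien-2-one | C=C(Oc1cc(OC)c(OC)cc1CC=C)/C(OC)=C\C(=O)CS(=O)(=O)c1ccccc1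
F5 | step 7 | (3E)-5-(2-allyl-4,5-dimethoxyphenoxy)-1-diazo-4-methoxy-1-(phenylsulfonyl)hexa-3,5-dien-2-one | C=C(Oc1cc(OC)c(OC)cc1CC=C)/C(OC)=C\C(=O)C(=[N+]=[N-])S(=O)(=O)c1ccccc1
F6 | step 7 | (1S,5S)-5-(2-allyl-4,5-dimethoxyphenoxy)-4-methoxy-1-(phenylsulfonyl)bicyclo[3.1.0]hex-3-en-2-one | O=C1C=C(OC)[C@@]2(Oc3cc(OC)c(OC)cc3CC=C)C[C@@]12S(=O)(=O)c1ccccc1
F7 | step 7 | (4R)-4-(2-allyl-4,5-dimethoxyphenoxy)-3,4-dimethoxy-6-(phenylsulfonyl)cyclohex-2-en-1-one, C6 epimer mixture | C=CCc1cc(OC)c(OC)cc1O[C@]1(OC)CC(S(=O)(=O)c2ccccc2)C(=O)C=C1OC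
F8 | step 10 | allyl [(4R)-4-(2-allyl-4,5-dimethoxyphenoxy)-4,5-dimethoxycyclohexa-1,5-dien-1-yl] carbonate | C=CCc1cc(OC)c(OC)cc1O[C@]1(OC)CC=C(OC(=O)OCC=C)C=C1OC
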